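The 3,3-dimethylnorbornane is not built as such. Its five-membered ring C2'–C1'–C7'–C4'–C3' (norbornane locants: spiro carbon, bridgehead, CH2 bridge, bridgehead, CMe2) is the cyclobutane C1'–C7'–C5'–C6' of a pinane (pinane locants), enlarged by the neighbouring spiro carbon C2'. The precursor is the spiro[chromane-2,2'-pinane] that forms in one step from diformylphloroglucinol, isovaleraldehyde and (−)-β-pinene. Acid ionises its tertiary C2'–O bond, whose leaving group is a vinylogous acid; two Wagner–Meerwein shifts (pinanyl to bornyl to 3,3-dimethylnorbornyl cation) follow, and the tethered phenol recloses the pyran ring on the rearranged skeleton. β-Pinene supplies both bridgeheads, the cycloaddition sets C4, the reversible closure sets the spiro centre.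

Key step: step 3

Locants: chromane atoms are unprimed, terpene atoms primed. Pinane (precursor of the key step) → norbornane (target): C1'→C1', C2'→C2', C3'→C6', C4'→C5', C5'→C4', C6'→C3', C7'→C7'.

Assumption (remark on the chemistry): in the 4S series the spiro epimer with the ether oxygen endo and the chromane CH2 exo on the norbornane, which is the target, is taken to be the more stable one, so that reversible C–O ionisation converges on it.

Step 1
Reactants: 1 phloroglucinol
Product: 2 2,4,6-trihydroxybenzene-1,3-dicarbaldehyde (2,4-diformylphloroglucinol)
Conditions: POCl3 (2.2 equiv), DMF (2.2 equiv), 1,4-dioxane, 0 → 23 °C; then H2O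
Reagents that add atoms: N,N-dimethylformamide CN(C)C=O (formyl carbon); water O (formyl oxygen)
Why: Vilsmeier–Haack formylation: the chloroiminium ion made from DMF and POCl3 substitutes the highly activated ring twice, each iminium group deactivates the ring so that the third substitution should be slow at this stoichiometry, and aqueous hydrolysis of the bis-iminium salt gives the dialdehyde.

Step 2
Reactants: 2 2,4-diformylphloroglucinol; 3 3-methylbutanal (isovaleraldehyde); 4 (1S,5S)-(−)-β-pinene
Product: 6 (1'R,2R,4S,5'S)-5,7-dihydroxy-6',6'-dimethyl-4-(2-methylpropyl)spiro[chromane-2,2'-bicyclo[3.1.1]heptane]-6,8-dicarbaldehyde, via o-quinone methide 5 (not isolated)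
Conditions: NaOAc (1 equiv), AcOH, 4 (4 equiv), 80 °C, sealed tube; chromatography
Reagents that add atoms: none
Why: Domino Knoevenagel condensation/inverse-electron-demand hetero-Diels–Alder reaction: 2 condenses with 3 at its free ring carbon to the (E)-o-quinone methide 5, whose heterodiene adds to the exocyclic alkene of 4 with oxygen at the disubstituted carbon and from the face anti to the gem-dimethyl bridge, and the orientation that keeps the heterodiene over the ring CH2 (C3') and away from the bridgehead C1' and the C7' methylene makes C4 S; this endo/exo preference is expected to be moderate, so the 4R epimer is removed by chromatography.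

Step 3
Reactants: 6 the spiro[chromane-2,2'-pinane] from step 2
Product: 11 (1'R,2R,4S,4'S)-5,7-dihydroxy-3',3'-dimethyl-4-(2-methylpropyl)spiro[chromane-2,2'-bicyclo[2.2.1]heptane]-6,8-dicarbaldehyde (target), via pinan-2-yl cation 7 (not isolated), via bornan-2-yl cation 8 (not isolated), via 3,3-dimethylnorbornan-2-yl cation 9 (not isolated), via exo-oxygen spiro epimer 10 (not isolated)
Conditions: TfOH (10 mol %), CH2Cl2 (0.02 M), −40 → 23 °C
Reagents that add atoms: none
Why: Catalytic TfOH ionises the tertiary C2'–O bond of 6 (the leaving group is a diformylphenol, a vinylogous carboxylic acid); the C1'–C6' bond, which lies anti to the departing oxygen, shifts from C1' to C2' and so turns the cyclobutane C1'–C6'–C5'–C7' of cation 7 into the cyclopentane C2'–C6'–C5'–C7'–C1' of cation 8, a second shift of C3' from C2' to C1' gives the tertiary cation 9, and the tethered phenol closes the ether on it (pinane locants of 6 throughout). The closest known reaction type is the acid-catalysed Wagner–Meerwein isomerisation of pinenes and 2-pinanyl derivatives to bornyl and camphene-type products. The carbocycle is not closed but enlarged by the two suprafacial 1,2-alkyl shifts, and the pyran ring recloses by six-membered capture of a tertiary cation by the phenol oxygen, which among the rearranged cations only 9 allows because 8 would need a seven-membered ether. C4' of 11 is the untouched C5' of 6, C1' keeps its place while the bicyclic frame dictates its configuration during the shifts, C4 is carried over from 6, and the spiro centre is set by reversible closure: exo capture should give 10 first, which re-ionises easily, and the equilibrium should settle on 11 with the larger CH2 exo, the oxygen endo and CMe2 and isobutyl both pseudo-equatorial on the pyran ring. The step needs the shift of C6' to outrun heterolysis of the same bond to a monocyclic p-menthenyl cation and the shift of C7'; the anti alignment of C1'–C6' with the leaving group, a non-nucleophilic acid in a non-polar solvent at low temperature and the internal nucleophile that can drain only 9 should secure this.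

Compound list
1 | phloroglucinol (benzene-1,3,5-triol) | Oc1cc(O)cc(O)c1 | starting material
2 | 2,4,6-trihydroxybenzene-1,3-dicarbaldehyde (2,4-diformylphloroglucinol) | O=Cc1c(O)cc(O)c(C=O)c1O | intermediate
3 | 3-methylbutanal (isovaleraldehyde) | CC(C)CC=O | starting material
4 | (1S,5S)-(−)-β-pinene (6,6-dimethyl-2-methylenebicyclo[3.1.1]heptane) | C=C1CC[C@H]2C[C@@H]1C2(C)C | starting material
5 | (E)-o-quinone methide: 2,4-diformyl-3,5-dihydroxy-6-(3-methylbutylidene)cyclohexa-2,4-dien-1-one | CC(C)C/C=C1/C(=O)C(C=O)=C(O)C(C=O)=C1O | intermediate
6 | (1'R,2R,4S,5'S)-5,7-dihydroxy-6',6'-dimethyl-4-(2-methylpropyl)spiro[chromane-2,2'-bicyclo[3.1.1]heptane]-6,8-dicarbaldehyde (ether oxygen anti to the gem-dimethyl bridge) | CC(C)C[C@H]1C[C@@]2(CC[C@H]3C[C@@H]2C3(C)C)Oc2c(C=O)c(O)c(C=O)c(O)c21 | intermediate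
7 | tertiary pinan-2-yl cation: 6,6-dimethylbicyclo[3.1.1]heptan-2-ylium carrying the 2-(3,5-diformyl-2,4,6-trihydroxyphenyl)-4-methylpentyl chain on C2 (benzylic centre and bridgeheads as in 6) | CC(C)C[C@@H](C[C+]1CC[C@H]2C[C@@H]1C2(C)C)c1c(O)c(C=O)c(O)c(C=O)c1O | intermediate
8 | secondary bornan-2-yl cation: 7,7-dimethylbicyclo[2.2.1]heptan-2-ylium carrying the same chain on bridgehead C1 | CC(C)C[C@@H](C[C@@]12CC[C@@H](C[CH+]1)C2(C)C)c1c(O)c(C=O)c(O)c(C=O)c1O | intermediate
9 | tertiary 3,3-dimethylnorbornan-2-yl cation: 3,3-dimethylbicyclo[2.2.1]heptan-2-ylium carrying the same chain on the cationic C2 | CC(C)C[C@@H](C[C+]1[C@@H]2CC[C@@H](C2)C1(C)C)c1c(O)c(C=O)c(O)c(C=O)c1O | intermediate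
10 | (1'R,2S,4S,4'S)-5,7-dihydroxy-3',3'-dimethyl-4-(2-methylpropyl)spiro[chromane-2,2'-bicyclo[2.2.1]heptane]-6,8-dicarbaldehyde (spiro epimer of the target, ether oxygen exo) | CC(C)C[C@H]1C[C@]2(Oc3c(C=O)c(O)c(C=O)c(O)c31)[C@@H]1CC[C@@H](C1)C2(C)C | intermediate
11 | (1'R,2R,4S,4'S)-5,7-dihydroxy-3',3'-dimethyl-4-(2-methylpropyl)spiro[chromane-2,2'-bicyclo[2.2.1]heptane]-6,8-dicarbaldehyde (ether oxygen endo, chromane CH2 exo, isobutyl cis to CMe2 across the pyran ring) | CC(C)C[C@H]1C[C@@]2(Oc3c(C=O)c(O)c(C=O)c(O)c31)[C@@H]1CC[C@@H](C1)C2(C)C | target

Total step count: 3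
Longest linear sequence: 3 steps (1 → 2 → 6 → 11)

Steps most likely to fail

Step 3. What may go wrong: heterolysis of the C1'–C6' bond of cation 7 to a monocyclic p-menthenyl cation, with loss of the bicyclic frame, may outrun the 1,2-shift, or the spiro centre may fail to equilibrate. Fallback: the ring expansion is moved to the hydrocarbon stage. Setting out from 4, isomerisation over acid-activated TiO2 (neat, 130–150 °C; the classical pinene-to-camphene Wagner–Meerwein isomerisation, which passes through α-pinene) and fractional distillation should give (1S,4R)-(−)-camphene F1. Its optical purity is checked against commercial (−)-camphene, because prolonged acid contact can erode it. F1 then replaces 4 under the conditions of step 2 with 2 and 3 (via 5). The heterodiene should add across the exocyclic alkene with oxygen at the ring carbon, giving 11 when oxygen enters from the endo face and 10 when it enters from the exo face; C4 epimers are removed by chromatography. 10 is converted into 11 with TfOH in CH2Cl2, which then only has to ionise and reclose the C–O bond at the stage of cation 9. The fallback returns to the route at 10 or 11.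

Step 2. What may go wrong: poor endo/exo discrimination at 80 °C (a low share of the 4S epimer), competing ene addition of 4 to 5, or oligomerisation of 5. Fallback: 5 is released from an isolated precursor at low temperature. Setting out from 2 and 3, condensation with p-toluenesulfinic acid (MeCN, 23 °C) should give the racemic benzylic sulfone 2,4,6-trihydroxy-5-[3-methyl-1-(4-methylphenylsulfonyl)butyl]benzene-1,3-dicarbaldehyde F2. One equivalent of NaHCO3 in CH2Cl2 containing an excess of 4 at 0 °C should expel sulfinate from the phenoxide, release 5 slowly and give 6, where the lower temperature should sharpen the face and endo/exo selection. The fallback returns to the route at 6.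

Step 1. What may go wrong: incomplete or excessive formylation (mono- and trialdehyde) and difficult separation of the polar products. Fallback: the hydroxyl groups are masked. Setting out from 1, O-methylation (Me2SO4, K2CO3, acetone, reflux) gives 1,3,5-trimethoxybenzene F3, which is also commercial. Rieche formylation (Cl2CHOMe, TiCl4, CH2Cl2, 0 °C) should give 2,4,6-trimethoxybenzene-1,3-dicarbaldehyde F4. BBr3 (CH2Cl2, −78 → 23 °C) then removes the three methyl groups, each ortho to a formyl group, and returns to the route at 2.

Further compounds
F1 | step 3 | (1S,4R)-(−)-camphene (2,2-dimethyl-3-methylenebicyclo[2.2.1]heptane) | C=C1[C@@H]2CC[C@@H](C2)C1(C)C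
F2 | step 2 | 2,4,6-trihydroxy-5-[3-methyl-1-(4-methylphenylsulfonyl)butyl]benzene-1,3-dicarbaldehyde (racemic) | CC(C)CC(c1c(O)c(C=O)c(O)c(C=O)c1O)S(=O)(=O)c1ccc(C)cc1
F3 | step 1 | 1,3,5-trimethoxybenzene | COc1cc(OC)cc(OC)c1
F4 | step 1 | 2,4,6-trimethoxybenzene-1,3-dicarbaldehyde | COc1cc(OC)c(C=O)c(OC)c1C=O
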